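A small charge of solid substrate is stirred in a closed flask, with the gas phase held at a fixed saturation level. How much of that charge ends up as target?

| setting | Thursday's | Friday's | flask |
|---|---|---|---|
| solid substrate | 0.70 mM | 1.1 mM | 0.50 mM |
| gas phase | 0.14 mM (held) | 0.14 mM (held) | 0.14 mM (held) |
| remark | run made earlier | run made earlier |  |
| time |  |  | 8.0 min |

| run | time / min | target / % |
|---|---|---|
| Thursday's | 2.50 | 10.6 |
| Thursday's | 5.00 | 12.8 |
| Thursday's | 8.00 | 13.9 |
| Thursday's | 10.0 | 14.7 |
| Friday's | 1.33 | 3.7 |
| Friday's | 3.00 | 6.4 |
| Friday's | 6.00 | 9.0 |
| Friday's | 10.0 | 9.6 |

(standard deviation of a reading: 0.5 percentage points)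

- given per volume of solution although it is solid: solid substrate
- at the start none of the solid substrate is in solution
- at the start none of the gas phase is in solution

* how much target there is at 8.0 min, in percent of the solid substrate charged
* the change that raises the amount of target at 8.0 min, in percent of the solid substrate charged most ("none" if none brings more than 2 percentage points) (north / south-west / north-west / south-east / none)
* amount of target at 8.0 min, in percent of the solid substrate charged, after south-west

- north: doubling the dissolution coefficient of the solid substrate, all else as stated
- south-west: doubling the transfer coefficient of the gas phase, all else as stated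
- north-west: doubling the solubility of the solid substrate, all else as stated
- south-east: doubling the saturation concentration of gas phase, all else as stated

Tom counts a rate. The gas is held, so he expects the supply to go on. He scales Friday's first reading, 3.7% at 1.33 min, to this flask's charge and to 8.0 min, and gets 49.0%.

Ines counts against the gas. Her gas quota is the saturation level as a fraction of the charge: 20.0% on Thursday, 12.7% on Friday, 28.0% in this flask. Thursday's 13.9% at 8.00 min, divided by its quota, gives 0.695. This is the ceiling share: late target divided by gas quota. Friday's larger charge gives 0.707 at 6.00 min and 0.754 at 10.0 min, each reading carrying 0.5 percentage points. Between those two readings Friday's target grows by 0.6 points, so Tom's straight line has bent.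

Ines commits to 19.5% for this flask. The share holds across the charges, so she expects north and north-west to stay below 2 points. South-east doubles the quota and promises 38.9%, so she picks south-east. The share says nothing about south-west.

The forecast sides with the ceiling at 20% (18% to 21.5%), but it tentatively picks north-west, differing from Ines, and for south-west it gives 21.5%, saying “Faster gas transfer only reaches the plateau sooner”.

The flask gives 19.3%, a ceiling share of 0.690. South-east is best, gaining 13 points where Ines reckoned 19.5% more. South-west gives 26.3%. Tom's line is right early: it gives 4.90% at 0.800 min, and the flask holds 5.41%.

    starting material + target → side product (k = 54.8 L mol⁻¹ s⁻¹)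
    dissolved gas → decomposed reagent (k = 0.0364 s⁻¹)
    solid substrate ⇌ starting material, rate k3*(cs3 - [starting material]) while solid is left; crystals form when [starting material] > cs3 (solubility = 0.180 mM, k = 0.215 s⁻¹)
    gas phase ⇌ dissolved gas, rate k4*(csat - [dissolved gas]) (kL = 0.0290 s⁻¹)
    starting material + dissolved gas → target (k = 108 L mol⁻¹ s⁻¹)

Has this flask come to rest? The charge nearly has. At 8.00 min starting material stands at 2.43% and solid substrate at 0%. At 80.0 min starting material is 0%, target 19.6% and side product 80.4%, up from 78.2%, and the later reading makes no difference to the answer. The gas goes on: 2.48 equiv has already passed by 8.0 min, and decomposed reagent climbs from 0.888 mM to 10.6 mM.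

For the neighbour flask with 2.0 mM of solid substrate, the quota is 7.00%, so the share gives 4.87%. That flask gives 4.71%.

All runs stem from a simulated flask with constants of no real substance, and the scatter is random.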